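## Retrosynthetic overview

1. Ester C–O bond: target ⇒ ent-labda-8(17),13(16),14-trien-19-ol + (E)-4-acetoxycinnamic acid; the 2-substituted butadiene ⇒ terminal alkyne + ethylene (enyne cross-metathesis).
2. C19 CH2OH and C3 CH2 ⇒ bicyclic 3-oxo 19-ester carrying a (+)-8-phenylmenthyl auxiliary (ester reduction frees alcohol and auxiliary; tosylhydrazone reduction deletes the ketone).
3. Key disconnection: C4–C5 and C9–C10 in one oxidative radical cascade of an acyclic (E,E)-dienyl α-methyl β-keto ester. The enolate carbon C4 is oxidised to an electrophilic α-keto radical and joined to the nucleophilic alkene carbon C5, so two donor carbons are coupled. Ring A closes first, ring B second, and copper-mediated termination gives the 8(17)-alkene.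
4. Acyclic precursor ⇒ keto ester dianion + allylic bromide; the bromide comes from geranyl bromide, 1-(trimethylsilyl)propyne and a SeO2 allylic oxidation.

Assumption: the (+)-8-phenylmenthyl ester is taken, by analogy with related auxiliary-controlled cyclisations (recalled, not verified here), to favour the ent series drawn; diastereomers are separated at 12.

Locants for the bicyclic compounds are labdane locants; C19 is the C4 carbon that is axial and cis to the C10 methyl.

## Route

Step 1
Reactants: 1 geranyl bromide; 2 1-(trimethylsilyl)propyne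
Product: 4 (E)-(6,10-dimethylundeca-5,9-dien-1-yn-1-yl)trimethylsilane, via lithiated silylpropyne 3 (not isolated)
Conditions: 2, n-BuLi, THF, −20 °C; then 1, −78 °C → rt
Reagents that add atoms: none
Why: Propargylic lithiation of the silylpropyne followed by SN2 alkylation at the primary allylic bromide gives the 1,5-enyne with the E-alkene untouched, the silyl group blocking the allenyl pathway and the alkyne C–H.

Step 2
Reactants: 4
Product: 5 (2E,6E)-2,6-dimethyl-11-(trimethylsilyl)undeca-2,6-dien-10-yn-1-ol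
Conditions: SeO2 (cat.), t-BuOOH, salicylic acid (cat.), CH2Cl2, 0 °C → rt (stop at partial conversion, recycle 4)
Reagents that add atoms: tert-butyl hydroperoxide, CC(C)(C)OO
Why: Sharpless-type catalytic SeO2 allylic oxidation (ene reaction then [2,3]-sigmatropic shift) attacks the most electron-rich, least hindered terminal trisubstituted alkene and delivers the E-configured primary allylic alcohol.

Step 3
Reactants: 5
Product: 6 [(5E,9E)-11-bromo-6,10-dimethylundeca-5,9-dien-1-yn-1-yl]trimethylsilane
Conditions: CBr4, PPh3, CH2Cl2, −20 → 0 °C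
Reagents that add atoms: carbon tetrabromide, BrC(Br)(Br)Br
Why: The Appel reaction converts the primary allylic alcohol to the bromide by SN2 displacement of the oxyphosphonium without allylic transposition or loss of E geometry.

Step 4
Reactants: 7 (+)-8-phenylmenthol [(1S,2R,5S)-5-methyl-2-(2-phenylpropan-2-yl)cyclohexan-1-ol]; 8 ethyl 2-methylacetoacetate
Product: 9 (+)-8-phenylmenthyl 2-methyl-3-oxobutanoate (C2 epimers)
Conditions: DMAP (cat.), toluene, reflux (−EtOH)
Reagents that add atoms: none
Why: DMAP-catalysed transesterification of a β-keto ester is driven by removal of ethanol, and the C2 epimer mixture is irrelevant because C2 later becomes a planar radical.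

Step 5
Reactants: 9; 6
Product: 11 (+)-8-phenylmenthyl (6E,10E)-2,6,10-trimethyl-3-oxo-15-(trimethylsilyl)pentadeca-6,10-dien-14-ynoate (C2 epimers), via keto ester dianion 10 (not isolated)
Conditions: 9, NaH, THF, 0 °C; n-BuLi, 0 °C; then 6, 0 °C; aq. HCl quench
Reagents that add atoms: none
Why: Weiler dianion alkylation: the more basic terminal carbanion of the 1,3-dicarbonyl dianion displaces the allylic bromide by SN2, attaching the chain at the ketone methyl and leaving both E-alkenes and the silylalkyne intact.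

Step 6
Reactants: 11
Product: 12 (+)-8-phenylmenthyl (4S,5S,9R,10S)-3-oxo-14-(trimethylsilyl)-15,16-dinorlabd-8(17)-en-13-yn-19-oate (ent-labdane series; trans-decalin, axial ester cis to the C10 methyl, equatorial C9 side chain)
Conditions: Mn(OAc)3·2H2O (2.2 equiv), Cu(OAc)2·H2O (1 equiv), degassed AcOH, 20 °C; chromatography
Reagents that add atoms: none
Why: Snider-type oxidative free-radical polyene cyclisation: one-electron oxidation of the keto ester enol by trivalent manganese reverses the polarity of C4, and the electrophilic α-keto radical adds 6-endo to the nucleophilic alkene carbon C5 (ring A); the tertiary C10 radical then closes ring B at C9 through a chair–chair transition state in which the E,E-alkenes set the trans fusion and the equatorial C9 chain, the anti arrangement of the two carbonyls puts the ester axial, and the aryl group of the auxiliary shields one face of the radical to set absolute configuration, before divalent copper oxidises the tertiary C8 radical with β-hydrogen loss from the methyl to give the exocyclic alkene.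

Step 7
Reactants: 12
Product: 14 (+)-8-phenylmenthyl (4R,5S,9R,10S)-14-(trimethylsilyl)-15,16-dinorlabd-8(17)-en-13-yn-19-oate, via C3 tosylhydrazone 13 (not isolated)
Conditions: TsNHNH2, PPTS (cat.), EtOH, 80 °C; then catecholborane, CHCl3, 0 °C → rt; NaOAc·3H2O, 60 °C
Reagents that add atoms: none
Why: Caglioti-type tosylhydrazone reduction in its catecholborane (Kabalka) form adds hydride to the C=N bond, expels sulfinate and loses N2 from the diazene to leave CH2 at C3 under near-neutral conditions that spare the exocyclic alkene, the silylalkyne and the hindered ester, with no stereocentre touched.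

Step 8
Reactants: 14
Product: 16 (4R,5S,9R,10S)-15,16-dinorlabd-8(17)-en-13-yn-19-ol, via silylated alkynol 15 (not isolated)
Conditions: LiAlH4, THF, 0 → 50 °C; aq. NaOH work-up; then K2CO3, MeOH, rt
Reagents that add atoms: none
Why: Hydride reduction of the neopentyl-type ester gives the C19 primary alcohol and returns the auxiliary alcohol 7 for reuse, and base-catalysed methanolysis then cleaves the alkynyl C–Si bond to free the terminal alkyne.

Step 9
Reactants: 16
Product: 17 (4R,5S,9R,10S)-labda-8(17),13(16),14-trien-19-ol (ent-labdane series)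
Conditions: second-generation Grubbs catalyst (H2IMes)(PCy3)Cl2Ru=CHPh (5 mol %), ethylene (1 atm), toluene, 80 °C
Reagents that add atoms: ethylene, C=C
Why: Ethylene–alkyne cross enyne metathesis: the ruthenium methylidene adds to the terminal alkyne and the resulting vinylcarbene is intercepted by ethylene to give the 2-substituted 1,3-butadiene directly, while the hindered 1,1-disubstituted exocyclic alkene can only undergo degenerate methylene exchange.

Step 10
Reactants: 17; 18 (E)-4-acetoxycinnamic acid
Product: 20 (4R,5S,9R,10S)-labda-8(17),13(16),14-trien-19-yl (2E)-3-(4-hydroxyphenyl)prop-2-enoate (target, CNP0131099.1), via acetylated coumarate 19 (not isolated)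
Conditions: 18, DCC, DMAP, CH2Cl2, 0 °C → rt; then pyrrolidine, rt
Reagents that add atoms: none
Why: Steglich esterification acylates the single hindered primary alcohol with retention of the E-cinnamate geometry, and aminolysis of the aryl acetate by pyrrolidine is far faster than attack on the neopentyl cinnamate, so the phenol is unmasked in the same flask.

## Compound list

1 | geranyl bromide, (2E)-1-bromo-3,7-dimethylocta-2,6-diene | CC(C)=CCC/C(C)=C/CBr | starting material
2 | 1-(trimethylsilyl)propyne | CC#C[Si](C)(C)C | starting material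
3 | [3-(trimethylsilyl)prop-2-yn-1-yl]lithium | [Li]CC#C[Si](C)(C)C | intermediate
4 | (E)-(6,10-dimethylundeca-5,9-dien-1-yn-1-yl)trimethylsilane | CC(C)=CCC/C(C)=C/CCC#C[Si](C)(C)C | intermediate
5 | (2E,6E)-2,6-dimethyl-11-(trimethylsilyl)undeca-2,6-dien-10-yn-1-ol | OC/C(C)=C/CC/C(C)=C/CCC#C[Si](C)(C)C | intermediate
6 | [(5E,9E)-11-bromo-6,10-dimethylundeca-5,9-dien-1-yn-1-yl]trimethylsilane | BrC/C(C)=C/CC/C(C)=C/CCC#C[Si](C)(C)C | intermediate
7 | (+)-8-phenylmenthol, (1S,2R,5S)-5-methyl-2-(2-phenylpropan-2-yl)cyclohexan-1-ol | CC(C)(c1ccccc1)[C@H]1CC[C@H](C)C[C@@H]1O | starting material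
8 | ethyl 2-methyl-3-oxobutanoate | CCOC(=O)C(C)C(C)=O | starting material
9 | (1S,2R,5S)-5-methyl-2-(2-phenylpropan-2-yl)cyclohexyl 2-methyl-3-oxobutanoate (C2 epimers) | CC(=O)C(C)C(=O)O[C@H]1C[C@@H](C)CC[C@@H]1C(C)(C)c1ccccc1 | intermediate
10 | sodium lithium dianion of 9 (enolate plus terminal carbanion) | [Li]CC(O[Na])=C(C)C(=O)O[C@H]1C[C@@H](C)CC[C@@H]1C(C)(C)c1ccccc1 | intermediate
11 | (+)-8-phenylmenthyl (6E,10E)-2,6,10-trimethyl-3-oxo-15-(trimethylsilyl)pentadeca-6,10-dien-14-ynoate (C2 epimers) | C[Si](C)(C)C#CCC/C=C(\C)CC/C=C(\C)CCC(=O)C(C)C(=O)O[C@H]1C[C@@H](C)CC[C@@H]1C(C)(C)c1ccccc1 | intermediate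
12 | (+)-8-phenylmenthyl (4S,5S,9R,10S)-3-oxo-14-(trimethylsilyl)-15,16-dinorlabd-8(17)-en-13-yn-19-oate | C[Si](C)(C)C#CCC[C@@H]1C(=C)CC[C@@H]2[C@](C)(C(=O)O[C@H]3C[C@@H](C)CC[C@@H]3C(C)(C)c3ccccc3)C(=O)CC[C@@]12C | intermediate
13 | C3 tosylhydrazone of 12 (4S,5S,9R,10S; C=N geometry not defined) | C[Si](C)(C)C#CCC[C@@H]1C(=C)CC[C@@H]2[C@](C)(C(=O)O[C@H]3C[C@@H](C)CC[C@@H]3C(C)(C)c3ccccc3)C(=NNS(=O)(=O)c3ccc(C)cc3)CC[C@@]12C | intermediate
14 | (+)-8-phenylmenthyl (4R,5S,9R,10S)-14-(trimethylsilyl)-15,16-dinorlabd-8(17)-en-13-yn-19-oate | C[Si](C)(C)C#CCC[C@@H]1C(=C)CC[C@@H]2[C@](C)(C(=O)O[C@H]3C[C@@H](C)CC[C@@H]3C(C)(C)c3ccccc3)CCC[C@@]12C | intermediate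
15 | (4R,5S,9R,10S)-14-(trimethylsilyl)-15,16-dinorlabd-8(17)-en-13-yn-19-ol | C[Si](C)(C)C#CCC[C@@H]1C(=C)CC[C@@H]2[C@](C)(CO)CCC[C@@]12C | intermediate
16 | (4R,5S,9R,10S)-15,16-dinorlabd-8(17)-en-13-yn-19-ol | C#CCC[C@@H]1C(=C)CC[C@@H]2[C@](C)(CO)CCC[C@@]12C | intermediate
17 | (4R,5S,9R,10S)-labda-8(17),13(16),14-trien-19-ol | C=CC(=C)CC[C@@H]1C(=C)CC[C@@H]2[C@](C)(CO)CCC[C@@]12C | intermediate
18 | (E)-4-acetoxycinnamic acid | CC(=O)Oc1ccc(/C=C/C(=O)O)cc1 | starting material
19 | (4R,5S,9R,10S)-labda-8(17),13(16),14-trien-19-yl (2E)-3-(4-acetoxyphenyl)prop-2-enoate | C=CC(=C)CC[C@@H]1C(=C)CC[C@@H]2[C@](C)(COC(=O)/C=C/c3ccc(OC(C)=O)cc3)CCC[C@@]12C | intermediate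
20 | (4R,5S,9R,10S)-labda-8(17),13(16),14-trien-19-yl (2E)-3-(4-hydroxyphenyl)prop-2-enoate | C=CC(=C)CC[C@@H]1C(=C)CC[C@@H]2[C@](C)(COC(=O)/C=C/c3ccc(O)cc3)CCC[C@@]12C | target

## Step count and weak points

Total step count: 10. Longest linear sequence: 9 (steps 1, 2, 3, 5, 6, 7, 8, 9, 10, from 1 to 20); step 4 is a one-step branch.

Step 6 is the most likely to fail. The facial control by the auxiliary on an α-methyl radical is argued by analogy, the exocyclic/endocyclic alkene ratio depends on the copper step, and the tertiary C8 radical could add to the pendant alkyne (kept down by a high Cu(OAc)2 concentration). The fallback sets out from 6 (with (−)-8-phenylmenthol F7) and comes back at 16. Heat F7 with 2,2,6-trimethyl-4H-1,3-dioxin-4-one in xylene to give (−)-8-phenylmenthyl acetoacetate F1. Alkylate its dianion (NaH, n-BuLi) with 6 to give the α-unsubstituted dienynyl keto ester F2. Cyclise F2 with Mn(OAc)3·2H2O and Cu(OAc)2·H2O in CF3CH2OH at −5 °C in the presence of Yb(OTf)3, where the chelated radical of an α-unsubstituted ester gives the strongest auxiliary control (expected in the opposite sense to step 6, hence the antipode of 7), to the C4-unsubstituted bicyclic keto ester F3. Then create the quaternary centre afterwards by enolate methylation (K2CO3, MeI, acetone), the electrophile entering anti to the angular methyl so that the ester remains axial, to reach F8, the (−)-8-phenylmenthyl analogue of 12, which is taken through steps 7 and 8 to 16.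

Step 7 may fail because the C3 ketone sits next to the quaternary C4 with its bulky axial ester, so hydrazone formation can stall. The fallback sets out from 12 and comes back at 14. Reduce the ketone with NaBH4 (MeOH, 0 °C) to the 3-hydroxy ester F4 (either C3 epimer serves). Convert it with 1,1'-thiocarbonyldiimidazole and DMAP to the 3-O-(imidazol-1-ylthiocarbonyl) ester F5. Remove the oxygen by Barton–McCombie radical deoxygenation (Bu3SnH, AIBN, toluene, 100 °C) to give 14.

Step 9 may fail because the vinylcarbene could be diverted by the exocyclic alkene or the catalyst could die before full conversion. The fallback sets out from 16 and comes back at 17. Markovnikov hydrosilylation of the terminal alkyne with benzyldimethylsilane and [Cp*Ru(MeCN)3]PF6 (acetone, rt) gives the 1,1-disubstituted α-vinylsilane F6. Fluoride-promoted Hiyama–Denmark coupling of F6 with vinyl bromide (TBAF, Pd2(dba)3, THF, rt) then gives diene 17.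

## Further compounds

F1 | step 6 | (1R,2S,5R)-5-methyl-2-(2-phenylpropan-2-yl)cyclohexyl 3-oxobutanoate | CC(=O)CC(=O)O[C@@H]1C[C@H](C)CC[C@H]1C(C)(C)c1ccccc1
F2 | step 6 | (−)-8-phenylmenthyl (6E,10E)-6,10-dimethyl-3-oxo-15-(trimethylsilyl)pentadeca-6,10-dien-14-ynoate | C[Si](C)(C)C#CCC/C=C(\C)CC/C=C(\C)CCC(=O)CC(=O)O[C@@H]1C[C@H](C)CC[C@H]1C(C)(C)c1ccccc1
F3 | step 6 | (−)-8-phenylmenthyl 3-oxo-14-(trimethylsilyl)-15,16,18-trinorlabd-8(17)-en-13-yn-19-oate, ring configuration as in 12, C4 epimerisable | C[Si](C)(C)C#CCC[C@@H]1C(=C)CC[C@@H]2C(C(=O)O[C@@H]3C[C@H](C)CC[C@H]3C(C)(C)c3ccccc3)C(=O)CC[C@@]12C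
F4 | step 7 | (+)-8-phenylmenthyl 3-hydroxy-14-(trimethylsilyl)-15,16-dinorlabd-8(17)-en-13-yn-19-oate, ring configuration as in 12, C3 not defined | C[Si](C)(C)C#CCC[C@@H]1C(=C)CC[C@@H]2[C@](C)(C(=O)O[C@H]3C[C@@H](C)CC[C@@H]3C(C)(C)c3ccccc3)C(O)CC[C@@]12C
F5 | step 7 | (+)-8-phenylmenthyl 3-[(1H-imidazol-1-ylcarbonothioyl)oxy]-14-(trimethylsilyl)-15,16-dinorlabd-8(17)-en-13-yn-19-oate, ring configuration as in 12 | C[Si](C)(C)C#CCC[C@@H]1C(=C)CC[C@@H]2[C@](C)(C(=O)O[C@H]3C[C@@H](C)CC[C@@H]3C(C)(C)c3ccccc3)C(OC(=S)n3ccnc3)CC[C@@]12C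
F6 | step 9 | (4R,5S,9R,10S)-13-[benzyl(dimethyl)silyl]-15,16-dinorlabda-8(17),13-dien-19-ol | C=C([Si](C)(C)Cc1ccccc1)CC[C@@H]1C(=C)CC[C@@H]2[C@](C)(CO)CCC[C@@]12C
F7 | step 6 | (−)-8-phenylmenthol, (1R,2S,5R)-5-methyl-2-(2-phenylpropan-2-yl)cyclohexan-1-ol | CC(C)(c1ccccc1)[C@@H]1CC[C@@H](C)C[C@H]1O
F8 | step 6 | (−)-8-phenylmenthyl (4S,5S,9R,10S)-3-oxo-14-(trimethylsilyl)-15,16-dinorlabd-8(17)-en-13-yn-19-oate | C[Si](C)(C)C#CCC[C@@H]1C(=C)CC[C@@H]2[C@](C)(C(=O)O[C@@H]3C[C@H](C)CC[C@H]3C(C)(C)c3ccccc3)C(=O)CC[C@@]12C
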